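Choosing among the three changes needs one number: how steeply the final level of target climbs with the reagent charged.

the same everywhere: solid substrate 0.43 M
- birch: reagent 0.21 M; run made earlier
- maple: reagent 0.32 M; run made earlier
- flask: reagent 0.430 M; time 12 h

| run | time / h | target / % | idle adduct / % |
|---|---|---|---|
| birch | 2.00 | 1.8 | 1.5 |
| birch | 4.00 | 4.3 | 1.2 |
| birch | 6.00 | 4.3 | 0.7 |
| birch | 8.00 | 6.0 | 0 |
| birch | 10.0 | 5.5 | 0.4 |
| birch | 12.0 | 6.3 | 1.1 |
| birch | 15.0 | 5.3 | 0.5 |
| maple | 0.833 | 0.9 | 0.9 |
| maple | 2.00 | 3.3 | 2.5 |
| maple | 4.00 | 5.7 | 2.4 |
| maple | 6.00 | 7.0 | 1.2 |
| maple | 8.00 | 7.8 | 1.3 |
| maple | 12.0 | 7.4 | 0.3 |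
| maple | 15.0 | 7.6 | 0.8 |

(standard deviation of a reading: 0.5 percentage points)

- amounts and yields of target count idle adduct too
- given per volume of solution although it is solid: solid substrate
- what may be going on: dissolved substrate + reagent -> target; solid substrate <-> dissolved substrate; reagent + target <-> idle adduct; 2 reagent -> homo dimer; reagent -> side product
- at the start none of the solid substrate is in solution

1. the target and idle adduct together standing at 12 h, as a percentage of the solid substrate charged
2. the change that raises the amount of target and idle adduct together at 12 h, in percent of the solid substrate charged most ("none" if none brings more than 2 percentage points) (Tuesday's / Sunday's / Saturday's / none)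
3. amount of target and idle adduct together at 12 h, in percent of the solid substrate charged, after Sunday's

- Tuesday's: doubling the solubility of the solid substrate, all else as stated
- Sunday's: doubling the amount of reagent, all else as stated
- Saturday's: doubling the dissolution coefficient of the solid substrate, all else as stated

The target readings already count the idle adduct, so they are the asked amount. In the maple run the curve starts slowly, with none of the solid substrate in solution at first: the reading at 0.833 h lies below the line through the reading at 2.00 h, whose slope is 0.0165 h⁻¹ of the charge. Both runs lie flat within the scatter from 8.00 h, and their readings from then on average to levels of 5.77% (birch) and 7.60% (maple).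

exponent = ln(maple level / birch level) / ln(maple reagent / birch reagent) = 0.652

This reagent exponent, the fractional rise of the level per fractional rise of the reagent charge, is a reading and carries the scatter. The reckoning here takes it to the flask, with the starting slope proportional to reagent:

level = maple level × (flask reagent / maple reagent)^exponent = 9.21%

slope = maple slope × flask reagent / maple reagent = 0.0222 h⁻¹

knee = level / slope = 4.16 h

So the flask's curve bends near 4.16 h, and 12 h is 2.88 knees, which puts it on its level. Sunday's multiplies that level by 1.57, giving 14.5%. Tuesday's doubles the rate of dissolving at the start and with it the early target rate, a factor 2 that this reckoning takes as a rough estimate for the level, larger than Sunday's, though the extra target also uses reagent. Saturday's doubles that rate at first, but not the level the dissolved substrate runs to. This reckoning therefore picks Tuesday's.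

The forecast, holding that “the reagent must be dying through dimer and side-product routes”, gives 10.4%, 16% and Tuesday's, with a level above this reckoning's.

The flask gives 9.63%, and 14.6% after Sunday's. Tuesday's adds 7 percentage points, Sunday's 5 points, Saturday's 4.2 points, so the best is Tuesday's.

    dissolved substrate + reagent → target (k = 0.0160 M⁻¹ min⁻¹)
    solid substrate ⇌ dissolved substrate, rate k2*(cs2 - [dissolved substrate]) while solid is left; crystals form when [dissolved substrate] > cs2 (solubility = 0.230 M, k = 0.00440 min⁻¹)
    reagent + target ⇌ idle adduct, settled at all times (K = 16.0 M⁻¹)
    2 reagent → homo dimer (k = 0.00510 M⁻¹ min⁻¹)
    reagent → side product (k = 0.00740 min⁻¹)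

Between this flask and Sunday's the exponent comes to 0.600. Carried from this flask to a neighbour flask with 1.1 M of reagent, 0.652 gives 17.8%, and that neighbour stands lower, at 16.5%. In this flask at 1.14 h, the reagent's half-life by the path to side product is 1.6 h, shorter than the 14 h by the path to target. At 12.0 h this flask's limiting reagent has 0.25% of its charge left, while 50.1% of the solid substrate charged stands dissolved.

The data were computed for substances that don't exist.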